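**Retrosynthetic overview**

- The target is four purchased benzene rings: A (4-hydroxy-3-methoxyphenyl), B (3-hydroxy-5-methoxy, substituted at C1 and C4), C (4-hydroxy-6-methoxy, substituted at C1 and C2) and D (3-hydroxyphenyl). No ring is constructed at any stage.
- The strategy rests on the central C(sp3)–C(sp3) bond of each CH2–CH2 bridge (ring A C1 to ring B C1, and ring C C2 to ring D C1). Both are benzyl–benzyl bonds, so each is traced back to an unsymmetrical dibenzyl sulfone ArCH2–SO2–CH2Ar'. A two-fold Ramberg–Bäcklund reaction forms both bonds, and one hydrogenation then saturates both alkenes and removes all four O-benzyl groups.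
- The bis-sulfone comes from the bis-sulfide. The single CH2 between ring B C4 and ring C C1 is cut to a ring B aryllithium (from a C4 bromide) and a ring C benzaldehyde whose carbonyl carbon is the orsellinate carboxyl carbon; ionic deoxygenation follows.
- Each half carries its thioether before the union. The C/D half comes from methyl orsellinate (selective 4-O-benzylation, 2-O-methylation, benzylic bromination, thiolate alkylation, ester to aldehyde). The A/B half comes from methyl 4-bromo-3,5-dihydroxybenzoate (desymmetrising alkylations, ester to benzyl bromide, thiolate alkylation).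
- The only rings closed are the two transient episulfones of the key step, which lose SO2 at once.

Key step: step 17

Remark: the target has no stereocentre or other stereogenic element, so it is achiral and no stereocontrol is required; the carbinol centre and the alkene geometry that arise on the way are both erased.

**Route**

Step 1
Reactants: 1 methyl orsellinate
Product: 2 methyl 4-(benzyloxy)-2-hydroxy-6-methylbenzoate
Conditions: BnBr (1.05 equiv), K2CO3, acetone, reflux
Reagents that add atoms: benzyl bromide, BrCc1ccccc1
Why: Williamson etherification, selective for the 4-OH because the 2-OH is tied up in a hydrogen bond to the ester carbonyl and is the less acidic and less nucleophilic phenol.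

Step 2
Reactants: 2 methyl 4-(benzyloxy)-2-hydroxy-6-methylbenzoate
Product: 3 methyl 4-(benzyloxy)-2-methoxy-6-methylbenzoate
Conditions: MeI (excess), K2CO3, DMF, 50 °C
Reagents that add atoms: iodomethane, CI
Why: Williamson methylation of the remaining chelated phenol, which should go to completion with excess MeI in a dipolar aprotic solvent.

Step 3
Reactants: 3 methyl 4-(benzyloxy)-2-methoxy-6-methylbenzoate
Product: 4 methyl 4-(benzyloxy)-2-(bromomethyl)-6-methoxybenzoate
Conditions: NBS (1.05 equiv), AIBN (cat.), PhCF3, 85 °C, hν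
Reagents that add atoms: N-bromosuccinimide, O=C1CCC(=O)N1Br
Why: Wohl–Ziegler radical bromination of the aryl methyl group, run in a non-polar solvent with radical initiation and a low bromine concentration to disfavour ionic bromination of the ring.

Step 4
Reactants: 5 3-(benzyloxy)benzyl alcohol
Product: 6 S-[3-(benzyloxy)benzyl] thioacetate
Conditions: AcSH, PPh3, DIAD, THF, 0 °C → rt
Reagents that add atoms: thioacetic acid, CC(=O)S
Why: Mitsunobu thioesterification, in which thioacetate displaces the oxyphosphonium of a primary benzylic alcohol by SN2.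

Step 5
Reactants: 4 methyl 4-(benzyloxy)-2-(bromomethyl)-6-methoxybenzoate; 6 S-[3-(benzyloxy)benzyl] thioacetate
Product: 8 methyl 4-(benzyloxy)-2-{[3-(benzyloxy)benzylthio]methyl}-6-methoxybenzoate, via 3-(benzyloxy)benzyl thiolate 7 (not isolated)
Conditions: K2CO3, degassed MeOH/THF, 0 °C → rt (6 and base first, then 4)
Reagents that add atoms: none
Why: Methanolysis of the thioacetate frees the thiolate, which should alkylate the benzylic bromide by SN2 (thio-Williamson) much faster than methoxide does; the methyl ester is unchanged in methanol.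

Step 6
Reactants: 8 methyl 4-(benzyloxy)-2-{[3-(benzyloxy)benzylthio]methyl}-6-methoxybenzoate
Product: 9 [4-(benzyloxy)-2-{[3-(benzyloxy)benzylthio]methyl}-6-methoxyphenyl]methanol
Conditions: LiAlH4, THF, 0 → 40 °C; Fieser work-up
Reagents that add atoms: none
Why: Hydride reduction of the hindered aryl ester to the benzylic alcohol; thioether and benzyl ethers are inert to LiAlH4.

Step 7
Reactants: 9 [4-(benzyloxy)-2-{[3-(benzyloxy)benzylthio]methyl}-6-methoxyphenyl]methanol
Product: 10 4-(benzyloxy)-2-{[3-(benzyloxy)benzylthio]methyl}-6-methoxybenzaldehyde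
Conditions: activated MnO2 (excess), CH2Cl2, rt
Reagents that add atoms: none
Why: MnO2 oxidation of an electron-rich benzylic alcohol should stop at the aldehyde and leave the dialkyl sulfide untouched.

Step 8
Reactants: 11 methyl 4-bromo-3,5-dihydroxybenzoate
Product: 12 methyl 3-(benzyloxy)-4-bromo-5-hydroxybenzoate
Conditions: BnBr (0.9 equiv), K2CO3, DMF, rt; unreacted 11 recovered
Reagents that add atoms: benzyl bromide, BrCc1ccccc1
Why: Williamson mono-etherification of a symmetrical diphenol, a statistical desymmetrisation run with a deficit of BnBr so that the mono-ether should predominate over the bis-ether and the diol can be recycled.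

Step 9
Reactants: 12 methyl 3-(benzyloxy)-4-bromo-5-hydroxybenzoate
Product: 13 methyl 3-(benzyloxy)-4-bromo-5-methoxybenzoate
Conditions: MeI (excess), K2CO3, DMF, rt
Reagents that add atoms: iodomethane, CI
Why: Williamson methylation of the single remaining phenol.

Step 10
Reactants: 13 methyl 3-(benzyloxy)-4-bromo-5-methoxybenzoate
Product: 14 [3-(benzyloxy)-4-bromo-5-methoxyphenyl]methanol
Conditions: DIBAL-H (2.5 equiv), CH2Cl2, −78 → 0 °C; Rochelle salt
Reagents that add atoms: none
Why: DIBAL-H reduction of the ester to the primary alcohol, chosen because it should not touch the aryl C–Br bond.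

Step 11
Reactants: 14 [3-(benzyloxy)-4-bromo-5-methoxyphenyl]methanol
Product: 15 3-(benzyloxy)-4-bromo-5-methoxybenzyl bromide
Conditions: PBr3, CH2Cl2, 0 °C
Reagents that add atoms: phosphorus tribromide, BrP(Br)Br
Why: Conversion of a benzylic alcohol into the bromide via its phosphite ester (SN2); the oxygens are meta to the benzylic carbon, so the bromide should be stable to handling.

Step 12
Reactants: 16 4-(benzyloxy)-3-methoxybenzyl alcohol
Product: 17 S-[4-(benzyloxy)-3-methoxybenzyl] thioacetate
Conditions: AcSH, PPh3, DIAD, THF, 0 °C → rt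
Reagents that add atoms: thioacetic acid, CC(=O)S
Why: Mitsunobu thioesterification of a primary benzylic alcohol, as in step 4.

Step 13
Reactants: 15 3-(benzyloxy)-4-bromo-5-methoxybenzyl bromide; 17 S-[4-(benzyloxy)-3-methoxybenzyl] thioacetate
Product: 19 3-(benzyloxy)-4-bromo-5-methoxybenzyl 4-(benzyloxy)-3-methoxybenzyl sulfide, via 4-(benzyloxy)-3-methoxybenzyl thiolate 18 (not isolated)
Conditions: K2CO3, degassed MeOH/THF, 0 °C → rt (17 and base first, then 15)
Reagents that add atoms: none
Why: In situ thioacetate methanolysis and SN2 thioether formation at the benzylic bromide; the aryl bromide is inert to thiolate under these conditions.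

Step 14
Reactants: 19 3-(benzyloxy)-4-bromo-5-methoxybenzyl 4-(benzyloxy)-3-methoxybenzyl sulfide; 10 4-(benzyloxy)-2-{[3-(benzyloxy)benzylthio]methyl}-6-methoxybenzaldehyde
Product: 21 racemic diaryl carbinol bis-sulfide [ring B C4–CH(OH)–C1 ring C], via aryllithium 20 (not isolated)
Conditions: n-BuLi (1.05 equiv), THF, −78 °C, 15 min; then 10, −78 → −30 °C; H2O
Reagents that add atoms: none
Why: Bromine–lithium exchange at −78 °C should outpace deprotonation next to sulfur or at the O-benzyl methylene, and the 2,6-dialkoxyaryllithium then adds 1,2 to the aldehyde; the new carbinol centre forms racemic and is removed in step 15.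

Step 15
Reactants: 21 racemic diaryl carbinol bis-sulfide
Product: 22 bis-sulfide diarylmethane (ring B C4–CH2–C1 ring C)
Conditions: Et3SiH (3 equiv), TFA (5 equiv), CH2Cl2, −20 → 0 °C
Reagents that add atoms: none
Why: Ionic hydrogenation, in which the carbinol ionises to a benzhydryl cation stabilised by four ortho/para oxygens and is reduced by the silane; any cyclic sulfonium formed with the ortho thioether should re-ionise and drain to product.

Step 16
Reactants: 22 bis-sulfide diarylmethane
Product: 23 bis(dibenzyl sulfone) of the tetra-O-benzyl diarylmethane core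
Conditions: mCPBA (4.4 equiv), CH2Cl2, 0 °C → rt
Reagents that add atoms: 3-chloroperoxybenzoic acid, OOC(=O)c1cccc(Cl)c1
Why: Peracid oxidation of both sulfides through the sulfoxides to the sulfones, which is much faster than attack on the alkoxyarenes.

Step 17
Reactants: 23 bis(dibenzyl sulfone)
Product: 26 tetra-O-benzyl bis-stilbene (drawn E,E), via bis(α-bromo sulfone) 24 (not isolated), via bis(episulfone) 25 (not isolated)
Conditions: CBr2F2 (excess), KOH/Al2O3, t-BuOH/CH2Cl2, 0 °C → rt
Reagents that add atoms: none
Why: At each sulfone, KOH on alumina removes a sulfonyl α-proton, the carbanion takes bromine from CBr2F2, the α'-carbanion displaces bromide in a 1,3-elimination to give an episulfone, and cheletropic loss of SO2 leaves the stilbene C=C. The closest known reaction is the one-pot Ramberg–Bäcklund olefination of dibenzyl sulfones to stilbenes with in situ halogenation (Chan's conditions), run here at two sites of one molecule. The only rings closed are the two transient thiirane 1,1-dioxides (3-exo-tet), and none remains in the product. No stereocentre is created, and the alkene geometry (E expected to predominate) is irrelevant because both alkenes are hydrogenated in step 18. The step needs halogenation only at the four sulfonyl α-CH2 groups and not at the diarylmethane CH2 or on the rings. This is secured by the much greater acidity of the sulfonyl benzylic positions and by the fact that CBr2F2 transfers bromine only to carbanions; all phenols are benzylated, so no phenoxide is present.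

Step 18
Reactants: 26 tetra-O-benzyl bis-stilbene
Product: 27 4-{2-[3-hydroxy-4-({4-hydroxy-2-[2-(3-hydroxyphenyl)ethyl]-6-methoxyphenyl}methyl)-5-methoxyphenyl]ethyl}-2-methoxyphenol (target)
Conditions: H2 (1 atm), 10% Pd/C, EtOAc/MeOH, rt
Reagents that add atoms: none
Why: Catalytic hydrogenation should saturate both stilbene double bonds and hydrogenolyse all four aryl benzyl ethers in one operation, while the diarylmethane and methyl ethers stay intact.

**Compound list**

1 | methyl orsellinate | COC(=O)c1c(C)cc(O)cc1O | starting material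
2 | methyl 4-(benzyloxy)-2-hydroxy-6-methylbenzoate | COC(=O)c1c(C)cc(OCc2ccccc2)cc1O | intermediate
3 | methyl 4-(benzyloxy)-2-methoxy-6-methylbenzoate | COC(=O)c1c(C)cc(OCc2ccccc2)cc1OC | intermediate
4 | methyl 4-(benzyloxy)-2-(bromomethyl)-6-methoxybenzoate | COC(=O)c1c(CBr)cc(OCc2ccccc2)cc1OC | intermediate
5 | 3-(benzyloxy)benzyl alcohol | OCc1cccc(OCc2ccccc2)c1 | starting material
6 | S-[3-(benzyloxy)benzyl] thioacetate | CC(=O)SCc1cccc(OCc2ccccc2)c1 | intermediate
7 | 3-(benzyloxy)benzyl thiol (potassium thiolate in the flask) | SCc1cccc(OCc2ccccc2)c1 | intermediate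
8 | methyl 4-(benzyloxy)-2-{[3-(benzyloxy)benzylthio]methyl}-6-methoxybenzoate | COC(=O)c1c(CSCc2cccc(OCc3ccccc3)c2)cc(OCc2ccccc2)cc1OC | intermediate
9 | [4-(benzyloxy)-2-{[3-(benzyloxy)benzylthio]methyl}-6-methoxyphenyl]methanol | OCc1c(CSCc2cccc(OCc3ccccc3)c2)cc(OCc2ccccc2)cc1OC | intermediate
10 | 4-(benzyloxy)-2-{[3-(benzyloxy)benzylthio]methyl}-6-methoxybenzaldehyde | O=Cc1c(CSCc2cccc(OCc3ccccc3)c2)cc(OCc2ccccc2)cc1OC | intermediate
11 | methyl 4-bromo-3,5-dihydroxybenzoate | COC(=O)c1cc(O)c(Br)c(O)c1 | starting material
12 | methyl 3-(benzyloxy)-4-bromo-5-hydroxybenzoate | COC(=O)c1cc(O)c(Br)c(OCc2ccccc2)c1 | intermediate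
13 | methyl 3-(benzyloxy)-4-bromo-5-methoxybenzoate | COC(=O)c1cc(OC)c(Br)c(OCc2ccccc2)c1 | intermediate
14 | [3-(benzyloxy)-4-bromo-5-methoxyphenyl]methanol | OCc1cc(OC)c(Br)c(OCc2ccccc2)c1 | intermediate
15 | 3-(benzyloxy)-4-bromo-5-methoxybenzyl bromide | BrCc1cc(OC)c(Br)c(OCc2ccccc2)c1 | intermediate
16 | 4-(benzyloxy)-3-methoxybenzyl alcohol | COc1cc(CO)ccc1OCc1ccccc1 | starting material
17 | S-[4-(benzyloxy)-3-methoxybenzyl] thioacetate | COc1cc(CSC(C)=O)ccc1OCc1ccccc1 | intermediate
18 | 4-(benzyloxy)-3-methoxybenzyl thiol (potassium thiolate in the flask) | COc1cc(CS)ccc1OCc1ccccc1 | intermediate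
19 | 3-(benzyloxy)-4-bromo-5-methoxybenzyl 4-(benzyloxy)-3-methoxybenzyl sulfide | COc1cc(CSCc2cc(OC)c(Br)c(OCc3ccccc3)c2)ccc1OCc1ccccc1 | intermediate
20 | aryllithium from 19 (Li in place of Br at ring B C4) | COc1cc(CSCc2cc(OC)c([Li])c(OCc3ccccc3)c2)ccc1OCc1ccccc1 | intermediate
21 | racemic diaryl carbinol bis-sulfide, ring B C4–CH(OH)–C1 ring C | COc1cc(CSCc2cc(OCc3ccccc3)c(C(O)c3c(CSCc4cccc(OCc5ccccc5)c4)cc(OCc4ccccc4)cc3OC)c(OC)c2)ccc1OCc1ccccc1 | intermediate
22 | bis-sulfide diarylmethane | COc1cc(CSCc2cc(OCc3ccccc3)c(Cc3c(CSCc4cccc(OCc5ccccc5)c4)cc(OCc4ccccc4)cc3OC)c(OC)c2)ccc1OCc1ccccc1 | intermediate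
23 | bis(dibenzyl sulfone) of the tetra-O-benzyl diarylmethane core | COc1cc(CS(=O)(=O)Cc2cc(OCc3ccccc3)c(Cc3c(CS(=O)(=O)Cc4cccc(OCc5ccccc5)c4)cc(OCc4ccccc4)cc3OC)c(OC)c2)ccc1OCc1ccccc1 | intermediate
24 | bis(α-bromo sulfone), one representative regioisomer, mixture of stereoisomers | COc1cc(CS(=O)(=O)C(Br)c2cc(OCc3ccccc3)c(Cc3c(CS(=O)(=O)C(Br)c4cccc(OCc5ccccc5)c4)cc(OCc4ccccc4)cc3OC)c(OC)c2)ccc1OCc1ccccc1 | intermediate
25 | bis(episulfone), two 2,3-diarylthiirane 1,1-dioxides, mixture of stereoisomers | COc1cc(C2C(c3cc(OCc4ccccc4)c(Cc4c(C5C(c6cccc(OCc7ccccc7)c6)S5(=O)=O)cc(OCc5ccccc5)cc4OC)c(OC)c3)S2(=O)=O)ccc1OCc1ccccc1 | intermediate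
26 | tetra-O-benzyl bis-stilbene (drawn E,E; geometry immaterial) | COc1cc(/C=C/c2cc(OCc3ccccc3)c(Cc3c(/C=C/c4cccc(OCc5ccccc5)c4)cc(OCc4ccccc4)cc3OC)c(OC)c2)ccc1OCc1ccccc1 | intermediate
27 | 4-{2-[3-hydroxy-4-({4-hydroxy-2-[2-(3-hydroxyphenyl)ethyl]-6-methoxyphenyl}methyl)-5-methoxyphenyl]ethyl}-2-methoxyphenol | COc1cc(CCc2cc(O)c(Cc3c(CCc4cccc(O)c4)cc(O)cc3OC)c(OC)c2)ccc1O | target

**Step count and risks**

Total step count: 18. Longest linear sequence: 11 (steps 1, 2, 3, 5, 6, 7, 14, 15, 16, 17, 18).

Steps most likely to fail:

1. Step 17 (double Ramberg–Bäcklund). The extrusion at the more hindered ring C/ring D sulfone may lag behind the other site while a second halogenation at an already brominated α-carbon competes. The outcome would be mixtures of mono-olefin and bromo-alkene material. The fallback separates halogenation from extrusion and moves it to the sulfide oxidation level. It sets out from bis-sulfide 22, which is chlorinated α to each sulfur with NCS (CCl4, 0 °C; the regiochemistry within each thioether is immaterial) to give the bis(α-chloro sulfide) F1. This is oxidised without purification with mCPBA to the bis(α-chloro sulfone) F2, and treatment with KOt-Bu in THF (classical Ramberg–Bäcklund of a preformed α-halo sulfone) comes back to the route at 26.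

2. Step 3 (benzylic bromination). Ionic bromination of the dialkoxy ring and hydrogen abstraction at the O-benzyl methylene may compete with the radical bromination of the aryl methyl group. The fallback avoids radical chemistry. It sets out from 3, which is deprotonated at the methyl group with LDA (THF, −78 °C, lateral lithiation of the ortho-toluate) and added inversely to bis[3-(benzyloxy)benzyl] disulfide F3, made from thioacetate 6 by K2CO3/MeOH and then I2. C-sulfenylation comes back to the route at 8, so 4 is not needed.

3. Step 15 (ionic deoxygenation). The ortho thioether sulfur may capture the benzhydryl cation as a cyclic sulfonium that then loses an S-benzyl group irreversibly, and a slow reduction would expose the electron-rich benzyl ethers to acid for longer. The fallback removes the nucleophilic sulfur before the cation is generated. It sets out from 21, which is oxidised at both thioethers with mCPBA to the carbinol bis-sulfone F4. Reduction of F4 with Et3SiH/TFA comes back to the route at 23, so 22 is not needed.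

**Further compounds**

F1 | step 17 | bis(α-chloro sulfide), one representative regioisomer, mixture of stereoisomers | COc1cc(C(Cl)SCc2cc(OCc3ccccc3)c(Cc3c(CSC(Cl)c4cccc(OCc5ccccc5)c4)cc(OCc4ccccc4)cc3OC)c(OC)c2)ccc1OCc1ccccc1
F2 | step 17 | bis(α-chloro sulfone), one representative regioisomer, mixture of stereoisomers | COc1cc(C(Cl)S(=O)(=O)Cc2cc(OCc3ccccc3)c(Cc3c(CS(=O)(=O)C(Cl)c4cccc(OCc5ccccc5)c4)cc(OCc4ccccc4)cc3OC)c(OC)c2)ccc1OCc1ccccc1
F3 | step 3 | bis[3-(benzyloxy)benzyl] disulfide | c1ccc(COc2cccc(CSSCc3cccc(OCc4ccccc4)c3)c2)cc1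
F4 | step 15 | racemic diaryl carbinol bis-sulfone | COc1cc(CS(=O)(=O)Cc2cc(OCc3ccccc3)c(C(O)c3c(CS(=O)(=O)Cc4cccc(OCc5ccccc5)c4)cc(OCc4ccccc4)cc3OC)c(OC)c2)ccc1OCc1ccccc1
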